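**Assumption:** (2Z,6E)-farnesol is taken as a purchasable single isomer from specialty isoprenoid suppliers (otherwise it can be separated from commercial mixed-isomer farnesol on AgNO3–silica).
**Numbering convention:** hexaprenyl numbering is used for the C30 chain. C1–C12 come from (2E,6E)-farnesol (C1 = its CH2O carbon) and C13–C24 from (2Z,6E)-farnesol (C13 = its CH2O carbon). The ring CH of the target is C14 (R) and the carbinol carbon is C15 (S).

## Retrosynthetic overview

1. Colleterpenol ⇒ its C1-phenylthio derivative (reductive C–S cleavage last).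
2. 14-membered ring ⇒ C1–C14 bond by intramolecular SN2 opening of a cis-(14R,15S)-14,15-epoxide by the C1 thioallyl anion. Inversion at C14 and retention of C15–O set both stereocentres from one epoxide. The trans epoxide of an all-E chain would give the C15 epimer, so a cis epoxide is required.
3. Linear epoxy-polyene ⇒ C12–C13 bond: C12 allylic sulfone anion from (2E,6E)-farnesol plus the triflate of 2,3-epoxy-(2Z,6E)-farnesol.
4. Epoxide ⇒ Sharpless asymmetric epoxidation of (2Z,6E)-farnesol with D-(−)-tartrate.
5. Ring order: oxirane first (step 5), then the 14-membered carbocycle (step 11), which consumes the oxirane.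

## Route

**Step 1**
Reactants: 1, (2E,6E)-farnesol
Product: 2, (2E,6E)-farnesyl tert-butyldimethylsilyl ether
Conditions: TBSCl, imidazole, DMF, 0 °C → rt
Reagents that add atoms: TBSCl, CC(C)(C)[Si](C)(C)Cl
Why: Standard silylation of a primary allylic alcohol, so that C1 carries no acidic or Pd-ionisable group during steps 7–8; no stereocentre involved.

**Step 2**
Reactants: 2
Product: 3, (2E,6E,10E)-12-hydroxyfarnesyl TBS ether
Conditions: SeO2 (cat.), t-BuOOH, CH2Cl2, 0 °C → rt; then NaBH4, EtOH, 0 °C
Reagents that add atoms: SeO2, O=[Se]=O, with t-BuOOH, CC(C)(C)OO, as terminal oxidant (adds one O)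
Why: SeO2/TBHP allylic oxidation (ene then [2,3]-sigmatropic shift) selectively hydroxylates the (E)-methyl of the terminal, most electron-rich alkene to give the (10E)-allylic alcohol; NaBH4 returns any over-oxidised enal.

**Step 3**
Reactants: 3
Product: 4, (2E,6E,10E)-12-bromofarnesyl TBS ether
Conditions: CBr4, PPh3, CH2Cl2, 0 °C
Reagents that add atoms: CBr4, BrC(Br)(Br)Br
Why: Appel bromination is a neutral SN2 reaction at the primary allylic carbon, so there is no allylic transposition and the TBS ether survives.

**Step 4**
Reactants: 4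
Product: 5, (2E,6E,10E)-12-(phenylsulfonyl)farnesyl TBS ether
Conditions: PhSO2Na, DMF, rt
Reagents that add atoms: sodium benzenesulfinate, [Na+].[O-]S(=O)c1ccccc1
Why: SN2 S-alkylation of the soft sulfinate at the primary allylic bromide gives the allylic sulfone with the 10E geometry intact.

**Step 5**
Reactants: 6, (2Z,6E)-farnesol
Product: 7, (2R,3S)-2,3-epoxy-(2Z,6E)-farnesol (cis epoxide)
Conditions: Ti(OiPr)4, D-(−)-DIPT, t-BuOOH, 4 Å MS, CH2Cl2, −20 °C
Reagents that add atoms: t-BuOOH, CC(C)(C)OO (adds one O)
Why: Katsuki–Sharpless asymmetric epoxidation touches only the allylic-alcohol alkene; D-(−)-tartrate gives the (2R,3S) cis epoxide (mirror image of the (2S,3R) product that L-(+)-tartrate gives with nerol-type Z-alcohols, about 90–94% ee expected), and these two centres become C14 and C15 of the target.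

**Step 6**
Reactants: 7
Product: 8, (2R,3S)-2,3-epoxy-(2Z,6E)-farnesyl triflate
Conditions: Tf2O, 2,6-lutidine, CH2Cl2, −78 °C; used crude at once
Reagents that add atoms: Tf2O, O=S(=O)(OS(=O)(=O)C(F)(F)F)C(F)(F)F
Why: Low-temperature O-triflation with a hindered base activates C13 without touching the epoxide stereocentres.

**Step 7**
Reactants: 5 and 8
Product: 9, (14R,15S)-14,15-epoxy-12-(phenylsulfonyl)-(2E,6E,10E,18E)-hexaprenyl TBS ether (C12 epimer mixture)
Conditions: 5 (1.2 equiv), n-BuLi (1.15 equiv), THF–DMPU, −78 °C; then 8, −78 °C; NH4Cl quench at −78 °C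
Reagents that add atoms: none
Why: α-Alkylation of the lithiated allylic sulfone by SN2 at the primary triflate is much faster than epoxide opening at −78 °C; the new C12 centre is an inconsequential mixture removed in step 8, and the cold quench prevents a second deprotonation and 3-exo cyclopropane formation.

**Step 8**
Reactants: 9
Product: 10, (14R,15S)-14,15-epoxy-(2E,6E,10E,18E)-hexaprenyl TBS ether
Conditions: Pd(dppp)Cl2 (10 mol %), LiBHEt3, THF, 0 °C
Reagents that add atoms: none
Why: Pd(0)-catalysed reductive desulfonylation (π-allyl formation, then hydride delivery at the carbon that bore sulfur) replaces C12–SO2Ph by C12–H with retention of the (10E)-alkene position and geometry; the trisubstituted epoxide and the silyl ether are inert at 0 °C.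

**Step 9**
Reactants: 10
Product: 11, (14R,15S)-14,15-epoxy-(2E,6E,10E,18E)-hexaprenol
Conditions: TBAF, THF, 0 °C → rt
Reagents that add atoms: none
Why: Fluoride-mediated desilylation frees the C1 allylic alcohol and leaves the epoxide and alkenes untouched.

**Step 10**
Reactants: 11
Product: 12, (14R,15S)-14,15-epoxy-(2E,6E,10E,18E)-hexaprenyl phenyl sulfide
Conditions: PhSSPh, n-Bu3P, pyridine, rt
Reagents that add atoms: diphenyl disulfide, c1ccccc1SSc1ccccc1
Why: The Hata reaction converts the primary allylic alcohol into the sulfide through an alkoxyphosphonium salt and SN2 by thiolate under neutral conditions, so the epoxide survives and there is no allylic shift.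

**Step 11**
Reactants: 12
Product: 13, (2S,5E)-6,10-dimethyl-2-[(3E,7E,11E)-4,8,12-trimethyl-2-(phenylthio)cyclotetradeca-3,7,11-trien-1-yl]undeca-5,9-dien-2-ol (ring C2 epimer mixture; ring C1 has the target's spatial arrangement, formally S while SPh is present)
Conditions: n-BuLi, DABCO, THF (0.005 M), −78 → −20 °C
Reagents that add atoms: none
Why: The Biellmann-type α-thioallyl anion attacks the less substituted epoxide carbon C14 intramolecularly (Kodama–Itô-type macrocyclisation) with inversion while the C15–O bond is retained, which converts the cis-(14R,15S) epoxide into the target's ring-CH and tertiary-carbinol configurations.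

**Step 12**
Reactants: 13
Product: 14, colleterpenol
Conditions: Li, EtNH2, −78 °C; NH4Cl quench
Reagents that add atoms: none
Why: Dissolving-metal reductive cleavage of the allylic C–S bond, with protonation at the less substituted C1 terminus, keeps the (E)-C2=C3 alkene; no stereocentre is touched.

## Compound list

1 | (2E,6E)-farnesol | CC(C)=CCC/C(C)=C/CC/C(C)=C/CO | starting material
2 | (2E,6E)-farnesyl TBS ether | CC(C)=CCC/C(C)=C/CC/C(C)=C/CO[Si](C)(C)C(C)(C)C | intermediate
3 | (2E,6E,10E)-12-hydroxyfarnesyl TBS ether | OC/C(C)=C/CC/C(C)=C/CC/C(C)=C/CO[Si](C)(C)C(C)(C)C | intermediate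
4 | (2E,6E,10E)-12-bromofarnesyl TBS ether | BrC/C(C)=C/CC/C(C)=C/CC/C(C)=C/CO[Si](C)(C)C(C)(C)C | intermediate
5 | (2E,6E,10E)-12-(phenylsulfonyl)farnesyl TBS ether | O=S(=O)(c1ccccc1)C/C(C)=C/CC/C(C)=C/CC/C(C)=C/CO[Si](C)(C)C(C)(C)C | intermediate
6 | (2Z,6E)-farnesol | CC(C)=CCC/C(C)=C/CC/C(C)=C\CO | starting material
7 | (2R,3S)-2,3-epoxy-(2Z,6E)-farnesol | OC[C@H]1O[C@@]1(C)CC/C=C(\C)CCC=C(C)C | intermediate
8 | (2R,3S)-2,3-epoxy-(2Z,6E)-farnesyl triflate | FC(F)(F)S(=O)(=O)OC[C@H]1O[C@@]1(C)CC/C=C(\C)CCC=C(C)C | intermediate
9 | (14R,15S)-14,15-epoxy-12-(phenylsulfonyl)hexaprenyl TBS ether, C12 epimers | CC(C)(C)[Si](C)(C)OC/C=C(\C)CC/C=C(\C)CC/C=C(\C)C(S(=O)(=O)c2ccccc2)C[C@H]1O[C@@]1(C)CC/C=C(\C)CCC=C(C)C | intermediate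
10 | (14R,15S)-14,15-epoxyhexaprenyl TBS ether | CC(C)(C)[Si](C)(C)OC/C=C(\C)CC/C=C(\C)CC/C=C(\C)CC[C@H]1O[C@@]1(C)CC/C=C(\C)CCC=C(C)C | intermediate
11 | (14R,15S)-14,15-epoxy-(2E,6E,10E,18E)-hexaprenol | OC/C=C(\C)CC/C=C(\C)CC/C=C(\C)CC[C@H]1O[C@@]1(C)CC/C=C(\C)CCC=C(C)C | intermediate
12 | (14R,15S)-14,15-epoxyhexaprenyl phenyl sulfide | c1ccc(cc1)SC/C=C(\C)CC/C=C(\C)CC/C=C(\C)CC[C@H]2O[C@@]2(C)CC/C=C(\C)CCC=C(C)C | intermediate
13 | 2-(phenylthio)colleterpenol (ring C2 epimers) | CC(C)=CCC/C(C)=C/CC[C@](C)(O)[C@H]1C(Sc2ccccc2)/C=C(\C)CC/C=C(\C)CC/C=C(\C)CC1 | intermediate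
14 | colleterpenol, (2S,5E)-6,10-dimethyl-2-[(1R,3E,7E,11E)-4,8,12-trimethylcyclotetradeca-3,7,11-trien-1-yl]undeca-5,9-dien-2-ol | CC(C)=CCC/C(C)=C/CC[C@](C)(O)[C@H]1C/C=C(\C)CC/C=C(\C)CC/C=C(\C)CC1 | target

## Totals and risks

Total step count: 12.
Longest linear sequence: 10 (steps 1–4 and 7–12, from (2E,6E)-farnesol).

The three steps most likely to fail:

1. **Step 11, macrocyclisation.** Risks are oligomerisation, γ-attack of the thioallyl anion and base-induced epoxide-to-allylic-alcohol isomerisation. Fallback: separate the stereochemistry from the ring closure. Open epoxy alcohol 7 intermolecularly at C2 with a vinyl or allyl cuprate (same inversion, same stereochemical outcome), elaborate the two arms, and close the ring at a remote allyl–allyl bond (C4–C5) by intramolecular alkylation of an allylic sulfone anion with an allylic bromide, then desulfonylate.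

2. **Step 7, sulfone anion plus epoxy triflate.** Risks are triflate decomposition and cyclopropane formation from the γ,δ-epoxy sulfone. Fallback: make C12–C13 with a non-allylic nucleophile. Alkylate the methyl acetoacetate dianion with 8 (or the corresponding iodide), build the (10E)-alkene by the Weiler enol phosphate/Me2CuLi sequence, and move the fragment union to C8–C9 as a conventional C9 allylic sulfone plus C8 allylic bromide coupling with a geraniol-derived partner.

3. **Step 8, desulfonylation of the C12 sulfone.** Both termini of this π-allyl are secondary, so the alkene may shift to C11=C12 or lose E geometry, and LiBHEt3 may attack the epoxide. Fallback: change the disconnection to C16–C17 so the sulfone sits on a carbon whose π-allyl is unambiguous. Couple geranyl phenyl sulfone anion with a C16 epoxy triflate made by Still–Gennari (Z)-olefination of a C1–C14 aldehyde, DIBAL reduction and Sharpless epoxidation.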